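**Plan**

- Retrosynthetic cuts: (a) the seven phenolic O–benzyl bonds, removed last; (b) the Cα–C3 bond between the stereocentre and C3 of the 4H‑chromen‑4‑one (pyranone) ring, giving a racemic α‑bromo ketone and a chromon‑3‑ylzinc; (c) in the ketone half Cα–Br, Cβ–aryl and Cα=Cβ; in the chromone half C3–I, O1–C2 and C2–C3.
- Forward: one phloroacetophenone is benzylated and divided. Half A: aldol to a chalcone, then conjugate arylation with α‑bromination (Cβ then carries two identical aryl groups and is not stereogenic). Half B: enaminone, then iodocyclisation closes the pyranone ring. The chain is joined at Cα–C3 and the ethers are cleaved.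
- Enabling feature: Cα is the only stereocentre, lies α to the C1 aryl‑ketone carbonyl and carries an sp2 carbon (C3 of the pyranone ring). Its bromide therefore gives a planar, ketone‑stabilised radical, and C3 can be delivered as an sp2 organozinc.
- Stereochemistry: a chiral Ni/pybox catalyst funnels both enantiomers of the bromide into (R)‑Cα (stereoconvergent cross‑coupling). The acidic centre is created in the penultimate step without base, and the last step is neutral.

Key step: step 7

Remark on the chemistry: the target is taken as the (R)‑enantiomer (CIP order at Cα: aroyl > chromon‑3‑yl > diarylmethyl > H, unchanged by benzylation). The sense of induction of the pybox ligand cannot be transferred with certainty from simpler ketones, so the ligand antipode that delivers (R) is to be fixed in a first analytical run; both antipodes are commercial.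

**Step 1**
Reactants: 1 2',4',6'‑trihydroxyacetophenone
Product: 2 1‑[2,4‑bis(benzyloxy)‑6‑hydroxyphenyl]ethan‑1‑one
Conditions: BnBr (2.1 equiv), K2CO3 (2.2 equiv), acetone, reflux
Reagents that add atoms: benzyl bromide, BrCc1ccccc1
Why: Williamson etherification in which the phenol hydrogen‑bonded to the acetyl carbonyl is the least reactive and should stay free, as needed later for the pyranone closure.

**Step 2** (on one part of 2)
Reactants: 2 1‑[2,4‑bis(benzyloxy)‑6‑hydroxyphenyl]ethan‑1‑one
Product: 3 1‑[2,4,6‑tris(benzyloxy)phenyl]ethan‑1‑one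
Conditions: BnBr (1.5 equiv), K2CO3, Bu4NI (cat.), DMF, 80 °C
Reagents that add atoms: benzyl bromide, BrCc1ccccc1
Why: Williamson etherification under forcing conditions should also alkylate the chelated phenol, giving a ketone with no free OH for the organometallic steps.

**Step 3**
Reactants: 3 1‑[2,4,6‑tris(benzyloxy)phenyl]ethan‑1‑one; 4 4‑(benzyloxy)benzaldehyde
Product: 5 (E)‑3‑[4‑(benzyloxy)phenyl]‑1‑[2,4,6‑tris(benzyloxy)phenyl]prop‑2‑en‑1‑one
Conditions: KOH (50 % aq.), EtOH/THF, rt
Reagents that add atoms: none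
Why: Claisen–Schmidt condensation between the only enolisable partner 3 and the non‑enolisable aldehyde 4, with E1cB dehydration expected to give the (E)‑chalcone.

**Step 4**
Reactants: 5 (E)‑3‑[4‑(benzyloxy)phenyl]‑1‑[2,4,6‑tris(benzyloxy)phenyl]prop‑2‑en‑1‑one; 6 [4‑(benzyloxy)phenyl]magnesium bromide
Product: 8 rac‑3,3‑bis[4‑(benzyloxy)phenyl]‑2‑bromo‑1‑[2,4,6‑tris(benzyloxy)phenyl]propan‑1‑one, via (Z)‑{3,3‑bis[4‑(benzyloxy)phenyl]‑1‑[2,4,6‑tris(benzyloxy)phenyl]prop‑1‑en‑1‑yl}oxy(trimethyl)silane 7 (not isolated)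
Conditions: 6 (1.15 equiv), CuBr·SMe2 (10 mol %), TMSCl (2 equiv), THF, −78 → −30 °C; concentrate, pentane, filter under Ar; then NBS (1.05 equiv), THF, −78 °C
Reagents that add atoms: N‑bromosuccinimide, O=C1CCC(=O)N1Br; chlorotrimethylsilane, C[Si](C)(C)Cl (remains in 7 only)
Why: copper‑catalysed, TMSCl‑accelerated conjugate addition of the aryl Grignard (1,2‑addition is blocked by the di‑ortho‑substituted aroyl group) gives the enol silane regiospecifically, and its bromination with NBS places Br at Cα only; Cα is deliberately racemic and Cβ is not stereogenic.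

**Step 5** (on the other part of 2)
Reactants: 2 1‑[2,4‑bis(benzyloxy)‑6‑hydroxyphenyl]ethan‑1‑one
Product: 9 (E)‑1‑[2,4‑bis(benzyloxy)‑6‑hydroxyphenyl]‑3‑(dimethylamino)prop‑2‑en‑1‑one
Conditions: DMF‑DMA (3 equiv), toluene, 95 °C
Reagents that add atoms: N,N‑dimethylformamide dimethyl acetal, COC(OC)N(C)C
Why: condensation of the acetyl CH3 with the amide acetal should give the (E)‑enaminone, which carries the future C2 of the pyranone ring.

**Step 6**
Reactants: 9 (E)‑1‑[2,4‑bis(benzyloxy)‑6‑hydroxyphenyl]‑3‑(dimethylamino)prop‑2‑en‑1‑one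
Product: 10 5,7‑bis(benzyloxy)‑3‑iodo‑4H‑chromen‑4‑one
Conditions: I2 (2 equiv), CHCl3, rt; aq. Na2S2O3 wash
Reagents that add atoms: iodine, II
Why: electrophilic iodination of the enaminone α‑carbon, 6‑exo‑trig attack of the phenol on the resulting iminium carbon and loss of dimethylamine (iodocyclisation of o‑hydroxyaryl enaminones) should give the 3‑iodochromone.

**Step 7**
Reactants: 8 rac‑3,3‑bis[4‑(benzyloxy)phenyl]‑2‑bromo‑1‑[2,4,6‑tris(benzyloxy)phenyl]propan‑1‑one; 10 5,7‑bis(benzyloxy)‑3‑iodo‑4H‑chromen‑4‑one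
Product: 12 5,7‑bis(benzyloxy)‑3‑{(2R)‑1,1‑bis[4‑(benzyloxy)phenyl]‑3‑oxo‑3‑[2,4,6‑tris(benzyloxy)phenyl]propan‑2‑yl}‑4H‑chromen‑4‑one, via [5,7‑bis(benzyloxy)‑4‑oxo‑4H‑chromen‑3‑yl]zinc iodide 11 (not isolated)
Conditions: 10, Zn dust (activated with BrCH2CH2Br/TMSCl), LiCl, THF, 25 °C; then 11 (1.3 equiv) added to 8, NiCl2·glyme (10 mol %), Ph‑pybox (one antipode, 13 mol %), glyme/THF, −30 °C
Reagents that add atoms: zinc, [Zn] (remains in 11 only, not in 12)
Why: A (pybox)Ni(I) species abstracts bromine from either enantiomer of 8 to give the same planar α‑keto radical at Cα (which erases the configuration of the racemate), the chromon‑3‑yl group passes from zinc to nickel, and capture of the radical by the chiral aryl–Ni(II) followed by C(sp3)–C(sp2) reductive elimination from Ni(III) forms the Cα–C3 bond. The closest known reaction type is the Ni/pybox‑catalysed stereoconvergent Negishi arylation of racemic secondary α‑bromo aryl ketones with arylzinc iodides at −30 °C, here with an sp2 zinc reagent in which C3 of the pyranone takes the place of the aryl carbon. No ring is closed in this step; the pyranone ring is brought in intact. The single new stereocentre Cα is set by the chiral ligand on nickel in the radical‑capture/reductive‑elimination sequence (catalyst control, both enantiomers of 8 converging on R), not by any element of the substrate. The step needs cross‑coupling to outrun loss of HBr from 8 (to the β,β‑diaryl enone) and enolisation of the acidic Cα–H of 12; the weakly basic organozinc, the absence of added base and the low temperature should secure this, and Cβ bears two identical aryl groups so that no diastereomers can arise.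

**Step 8**
Reactants: 12 5,7‑bis(benzyloxy)‑3‑{(2R)‑1,1‑bis[4‑(benzyloxy)phenyl]‑3‑oxo‑3‑[2,4,6‑tris(benzyloxy)phenyl]propan‑2‑yl}‑4H‑chromen‑4‑one
Product: 13 3‑[(2R)‑1,1‑bis(4‑hydroxyphenyl)‑3‑oxo‑3‑(2,4,6‑trihydroxyphenyl)propan‑2‑yl]‑5,7‑dihydroxy‑4H‑chromen‑4‑one (CNP0106875.1)
Conditions: H2 (1 atm), 10 % Pd/C, EtOAc/MeOH, rt, stopped at the calculated uptake
Reagents that add atoms: none
Why: neutral hydrogenolysis of the seven benzyl ethers should leave the hindered aryl ketone, the 3‑substituted chromone C2=C3 bond and the base‑labile Cα–H configuration untouched.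

**Compound list**

1 | 2',4',6'‑trihydroxyacetophenone | CC(=O)c1c(O)cc(O)cc1O | starting material
2 | 1‑[2,4‑bis(benzyloxy)‑6‑hydroxyphenyl]ethan‑1‑one | CC(=O)c1c(O)cc(OCc2ccccc2)cc1OCc1ccccc1 | intermediate
3 | 1‑[2,4,6‑tris(benzyloxy)phenyl]ethan‑1‑one | CC(=O)c1c(OCc2ccccc2)cc(OCc2ccccc2)cc1OCc1ccccc1 | intermediate
4 | 4‑(benzyloxy)benzaldehyde | O=Cc1ccc(OCc2ccccc2)cc1 | starting material
5 | (E)‑3‑[4‑(benzyloxy)phenyl]‑1‑[2,4,6‑tris(benzyloxy)phenyl]prop‑2‑en‑1‑one | O=C(/C=C/c1ccc(OCc2ccccc2)cc1)c1c(OCc2ccccc2)cc(OCc2ccccc2)cc1OCc1ccccc1 | intermediate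
6 | [4‑(benzyloxy)phenyl]magnesium bromide (THF solution) | Br[Mg]c1ccc(OCc2ccccc2)cc1 | starting material
7 | (Z)‑{3,3‑bis[4‑(benzyloxy)phenyl]‑1‑[2,4,6‑tris(benzyloxy)phenyl]prop‑1‑en‑1‑yl}oxy(trimethyl)silane (Z expected; geometry of no consequence) | C[Si](C)(C)O/C(=C\C(c1ccc(OCc2ccccc2)cc1)c1ccc(OCc2ccccc2)cc1)c1c(OCc2ccccc2)cc(OCc2ccccc2)cc1OCc1ccccc1 | intermediate
8 | rac‑3,3‑bis[4‑(benzyloxy)phenyl]‑2‑bromo‑1‑[2,4,6‑tris(benzyloxy)phenyl]propan‑1‑one | O=C(C(Br)C(c1ccc(OCc2ccccc2)cc1)c1ccc(OCc2ccccc2)cc1)c1c(OCc2ccccc2)cc(OCc2ccccc2)cc1OCc1ccccc1 | intermediate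
9 | (E)‑1‑[2,4‑bis(benzyloxy)‑6‑hydroxyphenyl]‑3‑(dimethylamino)prop‑2‑en‑1‑one | CN(C)/C=C/C(=O)c1c(O)cc(OCc2ccccc2)cc1OCc1ccccc1 | intermediate
10 | 5,7‑bis(benzyloxy)‑3‑iodo‑4H‑chromen‑4‑one | O=c1c(I)coc2cc(OCc3ccccc3)cc(OCc3ccccc3)c12 | intermediate
11 | [5,7‑bis(benzyloxy)‑4‑oxo‑4H‑chromen‑3‑yl]zinc iodide | O=c1c([Zn]I)coc2cc(OCc3ccccc3)cc(OCc3ccccc3)c12 | intermediate
12 | 5,7‑bis(benzyloxy)‑3‑{(2R)‑1,1‑bis[4‑(benzyloxy)phenyl]‑3‑oxo‑3‑[2,4,6‑tris(benzyloxy)phenyl]propan‑2‑yl}‑4H‑chromen‑4‑one | O=C(c1c(OCc2ccccc2)cc(OCc2ccccc2)cc1OCc1ccccc1)[C@@H](c1coc2cc(OCc3ccccc3)cc(OCc3ccccc3)c2c1=O)C(c1ccc(OCc2ccccc2)cc1)c1ccc(OCc2ccccc2)cc1 | intermediate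
13 | 3‑[(2R)‑1,1‑bis(4‑hydroxyphenyl)‑3‑oxo‑3‑(2,4,6‑trihydroxyphenyl)propan‑2‑yl]‑5,7‑dihydroxy‑4H‑chromen‑4‑one | O=C(c1c(O)cc(O)cc1O)[C@@H](c1coc2cc(O)cc(O)c2c1=O)C(c1ccc(O)cc1)c1ccc(O)cc1 | target

**Step count and risks**

Total step count: 8. Longest linear sequence: 6 steps (1, 2, 3, 4, 7, 8).

Steps most likely to fail:

1. Step 7. Capture of the doubly hindered α‑keto radical by the nickel–chromonyl species and the following reductive elimination may be slower than reduction or dehydrobromination of the bromide. Facial discrimination may also erode, because the aroyl group is di‑ortho‑substituted and the zinc reagent carries an ortho carbonyl. The fallback reverses the polarity of the partners and gives up asymmetric catalysis. It sets out from 8: zinc insertion (Zn, THF, rt, Reformatsky conditions) should give the bromozinc enolate F1. Palladium‑catalysed arylation of this zinc enolate with iodide 10 (Pd(dba)2/Q‑phos, THF, rt to 50 °C) should give the racemic heptabenzyl ether F2. Preparative chromatography on a chiral stationary phase then returns to the route at 12. The (S)‑enantiomer F3 is re‑equilibrated to F2 with catalytic DBU in toluene and recycled, so that the lability of Cα–H is put to use.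

2. Step 4. O‑Silylation of the magnesium enolate may be incomplete, NBS may brominate the electron‑rich benzyloxy‑arenes in competition, and HBr may be lost from the product during isolation. The fallback sets out from 5: rhodium‑catalysed 1,4‑addition of 4‑(benzyloxy)phenylboronic acid ([Rh(cod)OH]2, dioxane/H2O, 60 °C) should give the saturated ketone F4. Its lithium enolate (LiHMDS, THF, −78 °C) is then brominated by halophilic transfer from CBr4, which comes back to the route at 8. No free electrophilic bromine meets the arenes.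

3. Step 8. The C2=C3 bond of the pyranone ring may be over‑reduced, and configurational purity may be lost on the catalyst surface during the long contact time that seven ether cleavages require. The fallback sets out from 12: Lewis‑acid ether cleavage with BCl3 and pentamethylbenzene as cation scavenger (CH2Cl2, −78 °C) should lead directly to 13, without hydrogen and without base.

**Further compounds**

F1 | step 7 | bromozinc enolate of 3,3‑bis[4‑(benzyloxy)phenyl]‑1‑[2,4,6‑tris(benzyloxy)phenyl]propan‑1‑one (geometry not defined) | Br[Zn]OC(=CC(c1ccc(OCc2ccccc2)cc1)c1ccc(OCc2ccccc2)cc1)c1c(OCc2ccccc2)cc(OCc2ccccc2)cc1OCc1ccccc1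
F2 | step 7 | racemic heptabenzyl ether, rac‑5,7‑bis(benzyloxy)‑3‑{1,1‑bis[4‑(benzyloxy)phenyl]‑3‑oxo‑3‑[2,4,6‑tris(benzyloxy)phenyl]propan‑2‑yl}‑4H‑chromen‑4‑one | O=C(c1c(OCc2ccccc2)cc(OCc2ccccc2)cc1OCc1ccccc1)C(c1coc2cc(OCc3ccccc3)cc(OCc3ccccc3)c2c1=O)C(c1ccc(OCc2ccccc2)cc1)c1ccc(OCc2ccccc2)cc1
F3 | step 7 | (S)‑enantiomer of 12 | O=C(c1c(OCc2ccccc2)cc(OCc2ccccc2)cc1OCc1ccccc1)[C@H](c1coc2cc(OCc3ccccc3)cc(OCc3ccccc3)c2c1=O)C(c1ccc(OCc2ccccc2)cc1)c1ccc(OCc2ccccc2)cc1
F4 | step 4 | saturated ketone, 3,3‑bis[4‑(benzyloxy)phenyl]‑1‑[2,4,6‑tris(benzyloxy)phenyl]propan‑1‑one | O=C(CC(c1ccc(OCc2ccccc2)cc1)c1ccc(OCc2ccccc2)cc1)c1c(OCc2ccccc2)cc(OCc2ccccc2)cc1OCc1ccccc1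
F0 | step 8 | none | none
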